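**Plan**

- Retrosynthesis: the side-chain ester C–O bond is cut first, then the C4=O bond (quinone back to a 1-naphthol), then C2=C3 of ring B (two olefins), then C1–C2 (aldehyde plus alkenyl triflate), and last the C4–C4a allyl bond and the C1–C8a formyl bond on ring A.
- Forward: ring A is purchased as 1-bromo-2,5-dimethoxybenzene. The formyl carbon (future C1) is placed between bromine and methoxy, the neighbouring methyl ether is exchanged for a silyl ether (future O8), and bromine is replaced by allyl (future C3–C4, beside the C5 methoxy).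
- The side chain is joined by a Nozaki–Hiyama–Kishi coupling and oxidation. Ring B (C1–C4, C4a, C8a) then closes at C2=C3 by ring-closing metathesis and aromatises to the 1-naphthol. Oxidation at C4, desilylation and esterification finish the target.
- Enabling feature: C2=C3 of ring B lies between two carbons that can each end in a terminal olefin, C3 as the CH=CH2 of an allyl group on C4a and C2 as the α-methylene carbon of an aryl ketone at C1 on C8a. The ortho relationship of these two arms on ring A fixes C1=O beside O8 and C4 beside the C5 methoxy before the ring exists.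
- Stereochemistry: the single stereocentre (side-chain carbinol, S) is set by D-proline-catalysed α-aminoxylation of 6-methylhept-5-en-2-one and is carried through unchanged.

Key step: step 11

Remark on the chemistry: D-proline is assumed to deliver the 3S aminoxy ketone, by analogy with the R products that L-proline gives from cyclohexanone and from aldehydes.

**Route**

Step 1
Reactants: 1 1-bromo-2,5-dimethoxybenzene
Product: 3 2-bromo-3,6-dimethoxybenzaldehyde, via aryllithium 2 (not isolated)
Conditions: LiN(iPr)2 (1.1 equiv), THF, −78 °C; DMF, −78 → 0 °C; aq. HCl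
Reagents that add atoms: N,N-dimethylformamide, CN(C)C=O
Why: Directed ortho-lithiation with an amide base removes the ring proton flanked by bromine and methoxy (the most acidic one) without bromine–lithium exchange, and formylation of the aryllithium with DMF should give the aldehyde at that position.

Step 2
Reactants: 3 2-bromo-3,6-dimethoxybenzaldehyde
Product: 4 2-bromo-6-hydroxy-3-methoxybenzaldehyde
Conditions: BCl3 (1.2 equiv), CH2Cl2, −78 → 0 °C; H2O
Reagents that add atoms: none
Why: Chelation-controlled Lewis acid ether cleavage, in which boron binds the formyl oxygen and the adjacent methoxy oxygen in a six-membered chelate, so only the methyl ether ortho to the aldehyde should be cleaved.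

Step 3
Reactants: 4 2-bromo-6-hydroxy-3-methoxybenzaldehyde
Product: 5 2-bromo-3-methoxy-6-(triisopropylsilyloxy)benzaldehyde
Conditions: iPr3SiOTf, 2,6-lutidine, CH2Cl2, 0 °C
Reagents that add atoms: triisopropylsilyl trifluoromethanesulfonate, CC(C)[Si](OS(=O)(=O)C(F)(F)F)(C(C)C)C(C)C
Why: Silylation of a hydrogen-bonded phenol with a silyl triflate; the bulky triisopropylsilyl group is chosen because it should not shift to the benzylic oxygen formed in step 9 or to the naphthol oxygen formed in step 11.

Step 4
Reactants: 5 2-bromo-3-methoxy-6-(triisopropylsilyloxy)benzaldehyde; 6 allyltributylstannane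
Product: 7 2-allyl-3-methoxy-6-(triisopropylsilyloxy)benzaldehyde
Conditions: Pd(PPh3)4 (5 mol %), toluene, 105 °C
Reagents that add atoms: none
Why: Stille cross-coupling, in which oxidative addition of zerovalent palladium into the C–Br bond is assisted by the ortho formyl group and the allyl group is transferred from tin in preference to butyl.

Step 5
Reactants: 8 6-methylhept-5-en-2-one
Product: 9 (3S)-6-methyl-3-[(phenylamino)oxy]hept-5-en-2-one
Conditions: D-proline (30 mol %), PhNO (added slowly), 8 in threefold excess, DMF, 0 °C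
Reagents that add atoms: nitrosobenzene, O=Nc1ccccc1
Why: Proline-catalysed α-aminoxylation (O-selective nitroso aldol reaction), in which the more substituted enamine attacks the nitroso oxygen that is held by the carboxylic acid of D-proline on one face, which should set C3 as S, while the low nitroso concentration keeps an ene reaction at the trisubstituted olefin from competing.

Step 6
Reactants: 9 (3S)-6-methyl-3-[(phenylamino)oxy]hept-5-en-2-one
Product: 10 (3S)-3-hydroxy-6-methylhept-5-en-2-one
Conditions: CuSO4·5H2O (30 mol %), MeOH, 0 °C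
Reagents that add atoms: none
Why: Copper-catalysed N–O bond cleavage of an O-alkyl-N-arylhydroxylamine, a known way to release α-hydroxy ketones under neutral conditions that leave the olefin and the α-stereocentre untouched.

Step 7
Reactants: 10 (3S)-3-hydroxy-6-methylhept-5-en-2-one
Product: 11 (3S)-3-(tert-butyldimethylsilyloxy)-6-methylhept-5-en-2-one
Conditions: TBSCl, imidazole, DMF, 23 °C
Reagents that add atoms: tert-butyldimethylsilyl chloride, CC(C)(C)[Si](C)(C)Cl
Why: Imidazole-mediated silylation of a secondary alcohol, mild enough not to enolise the ketone toward the stereocentre.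

Step 8
Reactants: 11 (3S)-3-(tert-butyldimethylsilyloxy)-6-methylhept-5-en-2-one
Product: 13 (3S)-3-(tert-butyldimethylsilyloxy)-6-methylhepta-1,5-dien-2-yl trifluoromethanesulfonate, via potassium enolate 12 (not isolated)
Conditions: KN(SiMe3)2, THF, −78 °C (ketone added to base); PhNTf2, −78 → −20 °C
Reagents that add atoms: N-phenylbis(trifluoromethanesulfonimide), O=S(=O)(N(c1ccccc1)S(=O)(=O)C(F)(F)F)C(F)(F)F
Why: Enol triflate formation by kinetic deprotonation of the unhindered methyl group and O-sulfonylation of the enolate; the C3–H beside the bulky silyloxy group is not removed, so the stereocentre should stay intact.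

Step 9
Reactants: 7 2-allyl-3-methoxy-6-(triisopropylsilyloxy)benzaldehyde; 13 (3S)-3-(tert-butyldimethylsilyloxy)-6-methylhepta-1,5-dien-2-yl trifluoromethanesulfonate
Product: 14 1-[2-allyl-3-methoxy-6-(triisopropylsilyloxy)phenyl]-2-[(1S)-1-(tert-butyldimethylsilyloxy)-4-methylpent-3-enyl]prop-2-en-1-ol (both C1 epimers)
Conditions: CrCl2 (4 equiv), NiCl2 (2 mol %), DMF, 23 °C
Reagents that add atoms: none
Why: Nozaki–Hiyama–Kishi reaction, in which the alkenyl triflate adds oxidatively to zerovalent nickel, transmetalates to trivalent chromium and attacks only the aldehyde, so the silyl ethers and all three olefins should survive and the new carbinol centre, formed as a mixture, is erased in step 10.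

Step 10
Reactants: 14 1-[2-allyl-3-methoxy-6-(triisopropylsilyloxy)phenyl]-2-[(1S)-1-(tert-butyldimethylsilyloxy)-4-methylpent-3-enyl]prop-2-en-1-ol
Product: 15 1-[2-allyl-3-methoxy-6-(triisopropylsilyloxy)phenyl]-2-[(1S)-1-(tert-butyldimethylsilyloxy)-4-methylpent-3-enyl]prop-2-en-1-one
Conditions: Dess–Martin periodinane, CH2Cl2, 0 → 23 °C
Reagents that add atoms: none
Why: Dess–Martin oxidation of a secondary alcohol that is both benzylic and allylic, under near-neutral conditions that should leave the silyl ethers and the side-chain stereocentre (not α to the new carbonyl) unchanged.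

Step 11
Reactants: 15 1-[2-allyl-3-methoxy-6-(triisopropylsilyloxy)phenyl]-2-[(1S)-1-(tert-butyldimethylsilyloxy)-4-methylpent-3-enyl]prop-2-en-1-one
Product: 17 2-[(1S)-1-(tert-butyldimethylsilyloxy)-4-methylpent-3-enyl]-5-methoxy-8-(triisopropylsilyloxy)naphthalen-1-ol, via 4H-naphthalen-1-one 16 (not isolated)
Conditions: second-generation Grubbs catalyst RuCl2(=CHPh)(PCy3)(H2IMes) (5 mol %), 1,4-benzoquinone (10 mol %), toluene (high dilution), 60 °C
Reagents that add atoms: none
Why: The ruthenium benzylidene exchanges with the monosubstituted allyl olefin, the new alkylidene forms a ruthenacyclobutane with the 1,1-disubstituted enone olefin of the same molecule and cycloreverts with loss of ethene, joining C3 to C2. The closest known reaction type is the ring-closing metathesis of ortho-allylaryl vinyl ketones to 1-naphthols with second-generation ruthenium carbenes. Ring B closes as a six-membered carbocycle by olefin–olefin metathesis between the two ortho arms of ring A, and dienone 16 then tautomerises to the naphthol, an aromatisation that makes the closure irreversible. No stereocentre is formed, and the silyloxy-bearing carbon, which is not α to the carbonyl, should keep its S configuration. The step needs chemoselectivity among three olefins: the catalyst loads at the terminal allyl group, while the trisubstituted prenyl olefin is too hindered to initiate and could only close a four- or nine-membered ring, so six-ring closure onto the enone olefin should win. 1,4-Benzoquinone is added to suppress ruthenium hydride migration of the allyl double bond.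

Step 12
Reactants: 17 2-[(1S)-1-(tert-butyldimethylsilyloxy)-4-methylpent-3-enyl]-5-methoxy-8-(triisopropylsilyloxy)naphthalen-1-ol
Product: 18 2-[(1S)-1-(tert-butyldimethylsilyloxy)-4-methylpent-3-enyl]-5-methoxy-8-(triisopropylsilyloxy)naphthalene-1,4-dione
Conditions: (KSO3)2NO (3 equiv), aq. KH2PO4, acetone, 0 → 23 °C
Reagents that add atoms: potassium nitrosodisulfonate, [K+].[K+].[O]N(S(=O)(=O)[O-])S(=O)(=O)[O-]
Why: Teuber oxidation, in which one nitrosodisulfonate radical abstracts the naphthol hydrogen and a second adds through oxygen at C4 (the free position para to the hydroxyl) and eliminates imidodisulfonate to give the para-quinone, while ring A is protected from oxidation by its silylated and methylated oxygens.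

Step 13
Reactants: 18 2-[(1S)-1-(tert-butyldimethylsilyloxy)-4-methylpent-3-enyl]-5-methoxy-8-(triisopropylsilyloxy)naphthalene-1,4-dione
Product: 19 8-hydroxy-2-[(1S)-1-hydroxy-4-methylpent-3-enyl]-5-methoxynaphthalene-1,4-dione
Conditions: HF·pyridine, pyridine, THF, 0 → 23 °C
Reagents that add atoms: none
Why: Fluoride-mediated desilylation, in which the aryl silyl ether peri to the C1 carbonyl behaves as a vinylogous silyl ester and the secondary silyl ether follows, and the acidic medium avoids the base-induced tautomerisation of the hydroxyalkylquinone that would erase the stereocentre.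

Step 14
Reactants: 19 8-hydroxy-2-[(1S)-1-hydroxy-4-methylpent-3-enyl]-5-methoxynaphthalene-1,4-dione; 20 3-methylbut-2-enoic acid
Product: 21 (1S)-1-(8-hydroxy-5-methoxy-1,4-dioxo-1,4-dihydronaphthalen-2-yl)-4-methylpent-3-enyl 3-methylbut-2-enoate
Conditions: DCC, DMAP (10 mol %), CH2Cl2, 0 °C
Reagents that add atoms: none
Why: Steglich esterification, selective for the side-chain alcohol because the C8 hydroxyl is held in a hydrogen bond to the C1 carbonyl, with retention at the stereocentre because its C–O bond is not broken.

**Compound list**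

1 | 1-bromo-2,5-dimethoxybenzene | COc1ccc(OC)c(Br)c1 | starting material
2 | (2-bromo-3,6-dimethoxyphenyl)lithium | [Li]c1c(OC)ccc(OC)c1Br | intermediate
3 | 2-bromo-3,6-dimethoxybenzaldehyde | COc1ccc(OC)c(C=O)c1Br | intermediate
4 | 2-bromo-6-hydroxy-3-methoxybenzaldehyde | COc1ccc(O)c(C=O)c1Br | intermediate
5 | 2-bromo-3-methoxy-6-(triisopropylsilyloxy)benzaldehyde | COc1ccc(O[Si](C(C)C)(C(C)C)C(C)C)c(C=O)c1Br | intermediate
6 | allyltributylstannane | C=CC[Sn](CCCC)(CCCC)CCCC | starting material
7 | 2-allyl-3-methoxy-6-(triisopropylsilyloxy)benzaldehyde | C=CCc1c(OC)ccc(O[Si](C(C)C)(C(C)C)C(C)C)c1C=O | intermediate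
8 | 6-methylhept-5-en-2-one | CC(=O)CCC=C(C)C | starting material
9 | (3S)-6-methyl-3-[(phenylamino)oxy]hept-5-en-2-one | CC(=O)[C@H](CC=C(C)C)ONc1ccccc1 | intermediate
10 | (3S)-3-hydroxy-6-methylhept-5-en-2-one | CC(=O)[C@H](CC=C(C)C)O | intermediate
11 | (3S)-3-(tert-butyldimethylsilyloxy)-6-methylhept-5-en-2-one | CC(=O)[C@H](CC=C(C)C)O[Si](C)(C)C(C)(C)C | intermediate
12 | potassium (3S)-3-(tert-butyldimethylsilyloxy)-6-methylhepta-1,5-dien-2-olate | [K+].[O-]C(=C)[C@H](CC=C(C)C)O[Si](C)(C)C(C)(C)C | intermediate
13 | (3S)-3-(tert-butyldimethylsilyloxy)-6-methylhepta-1,5-dien-2-yl trifluoromethanesulfonate | C=C(OS(=O)(=O)C(F)(F)F)[C@H](CC=C(C)C)O[Si](C)(C)C(C)(C)C | intermediate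
14 | 1-[2-allyl-3-methoxy-6-(triisopropylsilyloxy)phenyl]-2-[(1S)-1-(tert-butyldimethylsilyloxy)-4-methylpent-3-enyl]prop-2-en-1-ol (both C1 epimers) | C=CCc1c(OC)ccc(O[Si](C(C)C)(C(C)C)C(C)C)c1C(O)C(=C)[C@H](CC=C(C)C)O[Si](C)(C)C(C)(C)C | intermediate
15 | 1-[2-allyl-3-methoxy-6-(triisopropylsilyloxy)phenyl]-2-[(1S)-1-(tert-butyldimethylsilyloxy)-4-methylpent-3-enyl]prop-2-en-1-one | C=CCc1c(OC)ccc(O[Si](C(C)C)(C(C)C)C(C)C)c1C(=O)C(=C)[C@H](CC=C(C)C)O[Si](C)(C)C(C)(C)C | intermediate
16 | 2-[(1S)-1-(tert-butyldimethylsilyloxy)-4-methylpent-3-enyl]-5-methoxy-8-(triisopropylsilyloxy)-4H-naphthalen-1-one | COc1ccc(O[Si](C(C)C)(C(C)C)C(C)C)c2c1CC=C([C@H](CC=C(C)C)O[Si](C)(C)C(C)(C)C)C2=O | intermediate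
17 | 2-[(1S)-1-(tert-butyldimethylsilyloxy)-4-methylpent-3-enyl]-5-methoxy-8-(triisopropylsilyloxy)naphthalen-1-ol | COc1ccc(O[Si](C(C)C)(C(C)C)C(C)C)c2c(O)c([C@H](CC=C(C)C)O[Si](C)(C)C(C)(C)C)ccc12 | intermediate
18 | 2-[(1S)-1-(tert-butyldimethylsilyloxy)-4-methylpent-3-enyl]-5-methoxy-8-(triisopropylsilyloxy)naphthalene-1,4-dione | COc1ccc(O[Si](C(C)C)(C(C)C)C(C)C)c2c1C(=O)C=C([C@H](CC=C(C)C)O[Si](C)(C)C(C)(C)C)C2=O | intermediate
19 | 8-hydroxy-2-[(1S)-1-hydroxy-4-methylpent-3-enyl]-5-methoxynaphthalene-1,4-dione | COc1ccc(O)c2c1C(=O)C=C([C@H](CC=C(C)C)O)C2=O | intermediate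
20 | 3-methylbut-2-enoic acid | CC(C)=CC(=O)O | starting material
21 | (1S)-1-(8-hydroxy-5-methoxy-1,4-dioxo-1,4-dihydronaphthalen-2-yl)-4-methylpent-3-enyl 3-methylbut-2-enoate | COc1ccc(O)c2c1C(=O)C=C([C@H](CC=C(C)C)OC(=O)C=C(C)C)C2=O | target

**Step count**

Total: 14 steps. Longest linear sequence: 10 steps (steps 1–4 and 9–14 from 1; the side-chain branch, steps 5–8 and 9–14 from 8, is equally long).

**Steps most likely to fail**

Step 11. The ruthenium alkylidene may engage the hindered, electron-poor 1,1-disubstituted enone olefin too slowly, so that migration of the allyl double bond and catalyst decay overtake ring closure. The fallback changes the oxidation level at which the ring is closed. It sets out from 14, whose 1,1-disubstituted olefin is not conjugated and should be more reactive. Ring-closing metathesis of 14 with RuCl2(=CHPh)(PCy3)(H2IMes) in CH2Cl2 at 40 °C should give 2-[(1S)-1-(tert-butyldimethylsilyloxy)-4-methylpent-3-enyl]-5-methoxy-8-(triisopropylsilyloxy)-1,4-dihydronaphthalen-1-ol F1. Oxidation of this alcohol with MnO2 in CH2Cl2 should give dienone 16, which tautomerises, and the fallback comes back to the route at 17.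

Step 5. Enamine formation toward the methyl group, attack at the nitroso nitrogen, or an ene reaction at the trisubstituted olefin may erode regioselectivity, chemoselectivity or enantiomeric purity. The fallback sets the stereocentre by auxiliary-controlled alkylation. It does not use 8; it starts from purchased (R)-4-benzyloxazolidin-2-one and rejoins the route at 10.
- N-Acylation (n-BuLi, (4-methoxybenzyloxy)acetyl chloride, THF, −78 °C) should give (4R)-4-benzyl-3-[(4-methoxybenzyloxy)acetyl]oxazolidin-2-one F2.
- Alkylation of its sodium enolate (NaN(SiMe3)2, THF, −78 °C) with 1-bromo-3-methylbut-2-ene, on the face away from the benzyl group, should give (4R)-4-benzyl-3-[(2S)-2-(4-methoxybenzyloxy)-5-methylhex-4-enoyl]oxazolidin-2-one F3.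
- AlMe3 and MeNHOMe·HCl in CH2Cl2 should convert it into (2S)-N-methoxy-2-(4-methoxybenzyloxy)-N,5-dimethylhex-4-enamide F4.
- MeMgBr in THF at 0 °C should give (3S)-3-(4-methoxybenzyloxy)-6-methylhept-5-en-2-one F5.
- DDQ in wet CH2Cl2 should remove the 4-methoxybenzyl group and give 10.

Step 9. Carbonyl addition to the doubly ortho-substituted aldehyde may be slow, so that protonation of the alkenylchromium species, or loss of its allylic silyloxy group by β-elimination to an allene, takes over. The fallback replaces the nickel/chromium coupling by an organolithium addition. It sets out from 13 and comes back to the route at 14.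
- Stannylation of 13 (Pd(PPh3)4, Me3SnSnMe3, LiCl, THF, 60 °C) should give tert-butyldimethyl{[(3S)-6-methyl-2-(trimethylstannyl)hepta-1,5-dien-3-yl]oxy}silane F6.
- Tin–lithium exchange with MeLi in THF at −78 °C should give [(3S)-3-(tert-butyldimethylsilyloxy)-6-methylhepta-1,5-dien-2-yl]lithium F7.
- Addition of F7 to aldehyde 7 at −78 °C with a cold quench should give 14. The triisopropylsilyl ether is expected to resist migration to the lithium alkoxide at that temperature.

**Further compounds**

F1 | step 11 | 2-[(1S)-1-(tert-butyldimethylsilyloxy)-4-methylpent-3-enyl]-5-methoxy-8-(triisopropylsilyloxy)-1,4-dihydronaphthalen-1-ol (both C1 epimers) | COc1ccc(O[Si](C(C)C)(C(C)C)C(C)C)c2c1CC=C([C@H](CC=C(C)C)O[Si](C)(C)C(C)(C)C)C2O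
F2 | step 5 | (4R)-4-benzyl-3-[(4-methoxybenzyloxy)acetyl]oxazolidin-2-one | COc1ccc(COCC(=O)N2[C@H](Cc3ccccc3)COC2=O)cc1
F3 | step 5 | (4R)-4-benzyl-3-[(2S)-2-(4-methoxybenzyloxy)-5-methylhex-4-enoyl]oxazolidin-2-one | COc1ccc(CO[C@@H](CC=C(C)C)C(=O)N2[C@H](Cc3ccccc3)COC2=O)cc1
F4 | step 5 | (2S)-N-methoxy-2-(4-methoxybenzyloxy)-N,5-dimethylhex-4-enamide | CON(C)C(=O)[C@H](CC=C(C)C)OCc1ccc(OC)cc1
F5 | step 5 | (3S)-3-(4-methoxybenzyloxy)-6-methylhept-5-en-2-one | CC(=O)[C@H](CC=C(C)C)OCc1ccc(OC)cc1
F6 | step 9 | tert-butyldimethyl{[(3S)-6-methyl-2-(trimethylstannyl)hepta-1,5-dien-3-yl]oxy}silane | C=C([Sn](C)(C)C)[C@H](CC=C(C)C)O[Si](C)(C)C(C)(C)C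
F7 | step 9 | [(3S)-3-(tert-butyldimethylsilyloxy)-6-methylhepta-1,5-dien-2-yl]lithium | [Li]C(=C)[C@H](CC=C(C)C)O[Si](C)(C)C(C)(C)C
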